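## Retrosynthetic overview

- **Feature used:** in ring B (O1, C2, C3, C3a, C7a) the triad O1–C7a–C3a is a latent lactone O–C(=O)–Cα. C2 and C3 are the trans C5 and C4 of that γ-butyrolactone. Ring A carries only H at C6 and C7, so these two carbons can come from an acetylene equivalent.
- **Side chain last:** allylic alcohol ⇐ enoate (i-Bu2AlH) ⇐ 5-carbaldehyde (Wittig) ⇐ 5-CH2OH (MnO2). Both primary alcohols are freed together from silyl ethers.
- **Ring A:** cut C7a–C7 and C5–C6. This is a [4+2] addition of the lactone-derived 2-silyloxy-3-[(E)-propenyl]-4,5-dihydrofuran to phenyl vinyl sulfoxide, followed by loss of PhSOH and silanol.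
- **Diene:** ⇐ γ-enolisation and O-silylation of an α-alkylidene lactone ⇐ aldol condensation of the lactone with 3-silyloxypropanal, which brings C4, C5 and the CH2O carbon on C5.
- **Lactone:** ⇐ Evans syn-aldol of a succinyl imide with 3,4,5-trimethoxybenzaldehyde, then lactonisation, which sets C2 and C3. Ring order: ring B first (as the lactone), ring A second.

Key step: step 9

Remark: TBS = tert-butyldimethylsilyl; the benzofuran locants of the target (O1, C2, C3, C3a, C4–C7, C7a) are used for the matching atoms of all intermediates; lithium, sodium and boron derivatives (enolates, alkoxides, carboxylates) of a numbered compound are treated as forms of that compound and carry no number of their own.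

## Route

Step 1
Reactants: 1 (R)-4-benzyl-1,3-oxazolidin-2-one; 2 methyl 4-chloro-4-oxobutanoate
Product: 3 methyl 4-[(4R)-4-benzyl-2-oxo-1,3-oxazolidin-3-yl]-4-oxobutanoate
Conditions: n-BuLi, THF, −78 °C; 2, −78 → 0 °C
Reagents that add atoms: none
Why: N-acylation of the lithiated oxazolidinone is standard imide formation, and at −78 °C the acyl chloride reacts far faster than the methyl ester.

Step 2
Reactants: 3 succinyl imide; 4 3,4,5-trimethoxybenzaldehyde
Product: 6 (4R)-4-benzyl-3-{[(2R,3R)-5-oxo-2-(3,4,5-trimethoxyphenyl)oxolan-3-yl]carbonyl}-1,3-oxazolidin-2-one (trans lactone), via syn-aldol adduct 5 (not isolated)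
Conditions: n-Bu2BOTf, Et3N, CH2Cl2, 0 °C; 4, −78 → 0 °C; pH 7 buffer, MeOH, 30% H2O2, 0 °C; PPTS (cat.), toluene, 60 °C
Reagents that add atoms: none
Why: In this Evans syn-aldol reaction only the chelating imide carbonyl is enolised, to the Z-boron enolate, the chair transition state with one face blocked by the benzyl group of the (R)-auxiliary sets the (R,R)-syn pair (future C3 and C2), and the γ-hydroxy ester then lactonises with retention at the carbinol carbon, which turns syn into the trans-4,5-lactone.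

Step 3
Reactants: 6 lactone imide
Product: 8 (2R,3R)-5-oxo-2-(3,4,5-trimethoxyphenyl)oxolane-3-carboxylic acid, via peroxy acid 7 (not isolated)
Conditions: LiOH, 30% H2O2, THF/H2O, 0 °C; Na2SO3; 1 M HCl to pH 2
Reagents that add atoms: hydrogen peroxide, OO
Why: In this hydroperoxide-mediated imide cleavage LiOOH attacks the exocyclic imide carbonyl, any lactone that opens recloses on acidification without touching a stereocentre, and the trans acid is also the thermodynamic epimer.

Step 4
Reactants: 8 lactone acid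
Product: 9 (4S,5R)-4-(hydroxymethyl)-5-(3,4,5-trimethoxyphenyl)oxolan-2-one
Conditions: BH3·SMe2, THF, 0 → 23 °C; H2O
Reagents that add atoms: none
Why: Chemoselective borane reduction takes the free acid through its acyloxyborane much faster than the lactone, and the neutral work-up avoids base-induced translactonisation onto the new primary alcohol.

Step 5
Reactants: 9 hydroxymethyl lactone
Product: 10 (4S,5R)-4-{[(TBS)oxy]methyl}-5-(3,4,5-trimethoxyphenyl)oxolan-2-one
Conditions: t-BuMe2SiCl, imidazole, CH2Cl2, 23 °C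
Reagents that add atoms: tert-butyldimethylsilyl chloride, CC(C)(C)[Si](C)(C)Cl
Why: This is a standard silyl ether formation on a primary alcohol, and a silyl group is chosen so that one later fluoride step frees both primary alcohols and no acid ever meets the ionisable p-alkoxycinnamyl alcohol.

Step 6
Reactants: 10 silyl-protected lactone; 11 3-[(TBS)oxy]propanal
Product: 12 (4S,5R)-3-{3-[(TBS)oxy]-1-hydroxypropyl}-4-{[(TBS)oxy]methyl}-5-(3,4,5-trimethoxyphenyl)oxolan-2-one (epimers at C3 of the lactone and at the carbinol carbon)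
Conditions: LiN(i-Pr)2, THF, −78 °C; 11; AcOH, −78 °C
Reagents that add atoms: none
Why: In this lithium enolate aldol addition the lactone has one enolisable position (future C3a) and no β-leaving group, addition at −78 °C outruns β-elimination of the aldehyde, and the two new stereocentres do not matter because steps 7 and 8 erase them.

Step 7
Reactants: 12 aldol adduct
Product: 14 (3E,4S,5R)-3-{3-[(TBS)oxy]propylidene}-4-{[(TBS)oxy]methyl}-5-(3,4,5-trimethoxyphenyl)oxolan-2-one, via mesylate 13 (not isolated)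
Conditions: MeSO2Cl, Et3N, CH2Cl2, 0 °C; DBU, 0 → 23 °C
Reagents that add atoms: methanesulfonyl chloride, CS(=O)(=O)Cl (its CH3SO2 group is held by 13 only and leaves again on the way to 14)
Why: Mesylation followed by E1cB elimination is the usual aldol-condensation sequence to α-alkylidene lactones, the E isomer should prevail, and either geometry would serve because C3a=C4 becomes a single bond in step 8.

Step 8
Reactants: 14 α-alkylidene lactone
Product: 15 (4S,5R)-2-[(TBS)oxy]-3-{(E)-3-[(TBS)oxy]prop-1-enyl}-4-{[(TBS)oxy]methyl}-5-(3,4,5-trimethoxyphenyl)-4,5-dihydrofuran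
Conditions: t-BuMe2SiOTf, Et3N, CH2Cl2, 0 °C; pentane, cold aq. NaHCO3; used crude
Reagents that add atoms: tert-butyldimethylsilyl trifluoromethanesulfonate, CC(C)(C)[Si](C)(C)OS(=O)(=O)C(F)(F)F
Why: In this soft vinylogous enolisation (silyl dienol ether formation) O-silylation of the lactone carbonyl places positive charge on C7a and C4, so only the exocyclic C5–H is acidified while the cross-conjugated C3–H and its stereocentre stay untouched, allylic 1,3-strain against the C3 substituent turns the CH2OSi group outward to give E-C4=C5, and no free dienolate forms that could expel the silyloxy group.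

Step 9
Reactants: 15 silyloxy diene; 16 phenyl vinyl sulfoxide (racemic)
Product: 19 (2R,3S)-3,5-bis{[(TBS)oxy]methyl}-2-(3,4,5-trimethoxyphenyl)-2,3-dihydro-1-benzofuran (trans), via sulfinyl cycloadduct 17 (not isolated), via cyclohexadiene ketal 18 (not isolated)
Conditions: 16 (3 equiv), 4 Å MS, toluene (1 M), 110 °C, sealed tube, Ar
Reagents that add atoms: none
Why: Proposed new method: the electron-rich ketene silyl acetal diene C7a=C3a–C4=C5 of 15 adds suprafacially to the electron-poor alkene of 16 in a thermal, normal-demand Diels–Alder reaction, its most nucleophilic terminus C5 bonding to the CH2 end, so that C5–C6 and C7a–C7 form and ring A closes as a six-membered carbocycle in an intermolecular [4+2] mode (17). At the same temperature the sulfoxide undergoes syn (Ei) elimination with a C6 hydrogen to give the 1,4-cyclohexadiene 18, which aromatises by 1,4-loss of t-BuMe2SiOH from C7a–OSi and C5–H. The closest known reaction types are the benzannulation of acyclic 1-alkoxy-1-silyloxy-1,3-dienes with alkynes or haloquinones and the use of aryl vinyl sulfoxides as acetylene equivalents, and the new element is a cyclic, lactone-derived ketene acetal that has to keep its ring oxygen. The selectivity needed is cleavage of C7a–OSi and not of C7a–O1: because O1 is tied to C3 through ring B, the silyloxy group sits in the inside position of the diene and therefore ends up pseudo-axial, parallel to both flanking π bonds and cis to the inside C5–H, whereas C7a–O1 is held near the ring plane by the five-membered ring, silanolate is the better leaving group, its departure leaves the better stabilised O-alkyl arenium ion, and no fluoride or aqueous acid is admitted before aromatisation because Si–O cleavage would open ring B. Regiochemistry, endo/exo and facial selectivity are irrelevant since C5, C7, C7a and sulfur all lose their stereochemical information, so no new stereocentre survives and C2 and C3 are spectators under neutral conditions. The s-cis rotamer is accessible because E-C4=C5 points only H inward and the C3 side chain destabilises the s-trans rotamer.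

Step 10
Reactants: 19 bis-silyl ether
Product: 20 [(2R,3S)-2-(3,4,5-trimethoxyphenyl)-2,3-dihydro-1-benzofuran-3,5-diyl]dimethanol
Conditions: Bu4NF, THF, 0 → 23 °C
Reagents that add atoms: none
Why: Fluoride-mediated desilylation cleaves both primary silyl ethers at once and leaves the aryl ethers, ring B and both stereocentres alone.

Step 11
Reactants: 20 diol
Product: 21 (2R,3S)-3-(hydroxymethyl)-2-(3,4,5-trimethoxyphenyl)-2,3-dihydro-1-benzofuran-5-carbaldehyde
Conditions: MnO2, CH2Cl2, 23 °C
Reagents that add atoms: none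
Why: Chemoselective MnO2 oxidation takes only the benzylic alcohol, which is activated by the para oxygen O1, while the saturated C3–CH2OH is not a substrate for this reagent.

Step 12
Reactants: 21 hydroxy aldehyde; 22 ethyl (triphenylphosphoranylidene)acetate
Product: 23 ethyl (E)-3-[(2R,3S)-3-(hydroxymethyl)-2-(3,4,5-trimethoxyphenyl)-2,3-dihydro-1-benzofuran-5-yl]prop-2-enoate
Conditions: 22, toluene, 80 °C
Reagents that add atoms: none
Why: The Wittig reaction of a stabilised ylide with an aromatic aldehyde should give the E-enoate and needs no added base, so the free alcohol and C2/C3 are safe.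

Step 13
Reactants: 23 enoate
Product: 24 (E)-3-[(2R,3S)-3-(hydroxymethyl)-2-(3,4,5-trimethoxyphenyl)-2,3-dihydro-1-benzofuran-5-yl]prop-2-en-1-ol (target)
Conditions: i-Bu2AlH (excess), CH2Cl2, −78 °C; Na2SO4·10H2O
Reagents that add atoms: none
Why: The 1,2-reduction of an enoate with i-Bu2AlH gives the E-allylic alcohol without conjugate reduction, one extra equivalent covers the free OH, and the neutral quench spares the acid-sensitive p-alkoxycinnamyl alcohol.

## Compound list

1 | (R)-4-benzyl-1,3-oxazolidin-2-one | O=C1N[C@H](Cc2ccccc2)CO1 | starting material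
2 | methyl 4-chloro-4-oxobutanoate | COC(=O)CCC(=O)Cl | starting material
3 | methyl 4-[(4R)-4-benzyl-2-oxo-1,3-oxazolidin-3-yl]-4-oxobutanoate | COC(=O)CCC(=O)N1[C@H](Cc2ccccc2)COC1=O | intermediate
4 | 3,4,5-trimethoxybenzaldehyde | COc1cc(C=O)cc(OC)c1OC | starting material
5 | methyl (3R,4R)-3-{[(4R)-4-benzyl-2-oxo-1,3-oxazolidin-3-yl]carbonyl}-4-hydroxy-4-(3,4,5-trimethoxyphenyl)butanoate (syn aldol) | COC(=O)C[C@H]([C@@H](O)c1cc(OC)c(OC)c(OC)c1)C(=O)N1[C@H](Cc2ccccc2)COC1=O | intermediate (not isolated)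
6 | (4R)-4-benzyl-3-{[(2R,3R)-5-oxo-2-(3,4,5-trimethoxyphenyl)oxolan-3-yl]carbonyl}-1,3-oxazolidin-2-one | COc1cc([C@@H]2OC(=O)C[C@H]2C(=O)N3[C@H](Cc4ccccc4)COC3=O)cc(OC)c1OC | intermediate
7 | (2R,3R)-5-oxo-2-(3,4,5-trimethoxyphenyl)oxolane-3-carboperoxoic acid | COc1cc([C@@H]2OC(=O)C[C@H]2C(=O)OO)cc(OC)c1OC | intermediate (not isolated)
8 | (2R,3R)-5-oxo-2-(3,4,5-trimethoxyphenyl)oxolane-3-carboxylic acid | COc1cc([C@@H]2OC(=O)C[C@H]2C(=O)O)cc(OC)c1OC | intermediate
9 | (4S,5R)-4-(hydroxymethyl)-5-(3,4,5-trimethoxyphenyl)oxolan-2-one | COc1cc([C@@H]2OC(=O)C[C@H]2CO)cc(OC)c1OC | intermediate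
10 | (4S,5R)-4-{[(TBS)oxy]methyl}-5-(3,4,5-trimethoxyphenyl)oxolan-2-one | COc1cc([C@@H]2OC(=O)C[C@H]2CO[Si](C)(C)C(C)(C)C)cc(OC)c1OC | intermediate
11 | 3-[(TBS)oxy]propanal | CC(C)(C)[Si](C)(C)OCCC=O | starting material
12 | (4S,5R)-3-{3-[(TBS)oxy]-1-hydroxypropyl}-4-{[(TBS)oxy]methyl}-5-(3,4,5-trimethoxyphenyl)oxolan-2-one (epimers at lactone C3 and carbinol carbon) | COc1cc([C@@H]2OC(=O)C(C(O)CCO[Si](C)(C)C(C)(C)C)[C@H]2CO[Si](C)(C)C(C)(C)C)cc(OC)c1OC | intermediate
13 | methanesulfonate of 12 | COc1cc([C@@H]2OC(=O)C(C(CCO[Si](C)(C)C(C)(C)C)OS(C)(=O)=O)[C@H]2CO[Si](C)(C)C(C)(C)C)cc(OC)c1OC | intermediate (not isolated)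
14 | (3E,4S,5R)-3-{3-[(TBS)oxy]propylidene}-4-{[(TBS)oxy]methyl}-5-(3,4,5-trimethoxyphenyl)oxolan-2-one | COc1cc([C@@H]2OC(=O)/C(=C/CCO[Si](C)(C)C(C)(C)C)[C@H]2CO[Si](C)(C)C(C)(C)C)cc(OC)c1OC | intermediate
15 | (4S,5R)-2-[(TBS)oxy]-3-{(E)-3-[(TBS)oxy]prop-1-enyl}-4-{[(TBS)oxy]methyl}-5-(3,4,5-trimethoxyphenyl)-4,5-dihydrofuran | COc1cc([C@@H]2OC(O[Si](C)(C)C(C)(C)C)=C(/C=C/CO[Si](C)(C)C(C)(C)C)[C@H]2CO[Si](C)(C)C(C)(C)C)cc(OC)c1OC | intermediate (key-step precursor)
16 | phenyl vinyl sulfoxide (racemic) | C=CS(=O)c1ccccc1 | starting material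
17 | (2R,3S)-7a-[(TBS)oxy]-3,5-bis{[(TBS)oxy]methyl}-7-(phenylsulfinyl)-2-(3,4,5-trimethoxyphenyl)-2,3,5,6,7,7a-hexahydro-1-benzofuran (C7a–OSi cis to C5–H; drawn for attack on the face opposite the C3 side chain; epimers at C7 and S) | COc1cc([C@@H]2O[C@]3(O[Si](C)(C)C(C)(C)C)C(S(=O)c4ccccc4)C[C@H](CO[Si](C)(C)C(C)(C)C)C=C3[C@H]2CO[Si](C)(C)C(C)(C)C)cc(OC)c1OC | intermediate (not isolated)
18 | (2R,3S)-7a-[(TBS)oxy]-3,5-bis{[(TBS)oxy]methyl}-2-(3,4,5-trimethoxyphenyl)-2,3,5,7a-tetrahydro-1-benzofuran (C7a–OSi cis to C5–H; same facial isomer drawn) | COc1cc([C@@H]2O[C@]3(O[Si](C)(C)C(C)(C)C)C=C[C@H](CO[Si](C)(C)C(C)(C)C)C=C3[C@H]2CO[Si](C)(C)C(C)(C)C)cc(OC)c1OC | intermediate (not isolated)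
19 | (2R,3S)-3,5-bis{[(TBS)oxy]methyl}-2-(3,4,5-trimethoxyphenyl)-2,3-dihydro-1-benzofuran | COc1cc([C@@H]2Oc3ccc(CO[Si](C)(C)C(C)(C)C)cc3[C@H]2CO[Si](C)(C)C(C)(C)C)cc(OC)c1OC | intermediate (key-step product)
20 | [(2R,3S)-2-(3,4,5-trimethoxyphenyl)-2,3-dihydro-1-benzofuran-3,5-diyl]dimethanol | COc1cc([C@@H]2Oc3ccc(CO)cc3[C@H]2CO)cc(OC)c1OC | intermediate
21 | (2R,3S)-3-(hydroxymethyl)-2-(3,4,5-trimethoxyphenyl)-2,3-dihydro-1-benzofuran-5-carbaldehyde | COc1cc([C@@H]2Oc3ccc(C=O)cc3[C@H]2CO)cc(OC)c1OC | intermediate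
22 | ethyl (triphenylphosphoranylidene)acetate | CCOC(=O)C=P(c1ccccc1)(c1ccccc1)c1ccccc1 | starting material
23 | ethyl (E)-3-[(2R,3S)-3-(hydroxymethyl)-2-(3,4,5-trimethoxyphenyl)-2,3-dihydro-1-benzofuran-5-yl]prop-2-enoate | COc1cc([C@@H]2Oc3ccc(/C=C/C(=O)OCC)cc3[C@H]2CO)cc(OC)c1OC | intermediate
24 | (E)-3-[(2R,3S)-3-(hydroxymethyl)-2-(3,4,5-trimethoxyphenyl)-2,3-dihydro-1-benzofuran-5-yl]prop-2-en-1-ol | COc1cc([C@@H]2Oc3ccc(/C=C/CO)cc3[C@H]2CO)cc(OC)c1OC | target

## Step count and risks

Total step count: 13.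
Longest linear sequence: 13 steps (1 and 2 to 24).

### Step 9 (ring A benzannulation)

**What may go wrong:**
- The crowded diene, with its silyloxy group in the inside position, may add too slowly.
- The ketene acetal may hand its silyl group to the sulfoxide oxygen and start a Pummerer-type consumption of both partners.
- Aromatisation may proceed by cleavage of C7a–O1 and so open ring B.

**Fallback:** it uses known reaction types only, with ring A bought and ring B closed last. It sets out from 1 and 4 and comes back to the route at 23.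

Commercial 2-(5-bromo-2-hydroxyphenyl)acetic acid is treated with MeOCH2Cl/i-Pr2NEt to give methoxymethyl 2-[5-bromo-2-(methoxymethoxy)phenyl]acetate F1. LiOH cleaves the ester to 2-[5-bromo-2-(methoxymethoxy)phenyl]acetic acid F2. t-BuCOCl/Et3N converts this into 2-[5-bromo-2-(methoxymethoxy)phenyl]acetic 2,2-dimethylpropanoic anhydride F3. The lithium salt of 1 is then acylated to (4R)-4-benzyl-3-{[5-bromo-2-(methoxymethoxy)phenyl]acetyl}-1,3-oxazolidin-2-one F4.

An Evans syn-aldol reaction with 4 (n-Bu2BOTf, i-Pr2NEt, CH2Cl2, −78 → 0 °C) uses the same enolate face as step 2. It should give (4R)-4-benzyl-3-{(2R,3R)-2-[5-bromo-2-(methoxymethoxy)phenyl]-3-hydroxy-3-(3,4,5-trimethoxyphenyl)propanoyl}-1,3-oxazolidin-2-one F5. LiBH4 (Et2O, H2O, 0 °C) removes the auxiliary reductively to give (1R,2S)-2-[5-bromo-2-(methoxymethoxy)phenyl]-1-(3,4,5-trimethoxyphenyl)propane-1,3-diol F6.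

Aqueous HCl in THF takes off the acetal, and the freed phenol captures the 3,4,5-trimethoxybenzylic cation. C3 directs this closure to the trans ring, [(2R,3S)-5-bromo-2-(3,4,5-trimethoxyphenyl)-2,3-dihydro-1-benzofuran-3-yl]methanol F7. A Heck reaction with ethyl acrylate (Pd(OAc)2, P(o-tol)3, Et3N, DMF, 100 °C) then gives 23.

### Step 8 (diene formation)

**What may go wrong:**
- The silyl triflate may assist ionisation of the allylic C–OSi bond of the product, a vinylogous loss of silanol to a 2,4-dienyl lactone.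
- O-silylation of the weakly basic lactone carbonyl may be incomplete.
- The ketene acetal may hydrolyse on handling.

**Fallback:** it sets out from 14 and comes back at 15, and it takes the double bond out of conjugation first so that no silyl triflate is needed.

LiN(i-Pr)2 in THF/DMPU at −78 °C, followed by kinetic α-protonation with AcOH at −78 °C (deconjugative protonation of a dienolate), should give (4S,5R)-3-{(E)-3-[(TBS)oxy]prop-1-enyl}-4-{[(TBS)oxy]methyl}-5-(3,4,5-trimethoxyphenyl)oxolan-2-one F8. Its doubly activated C3a–H allows ordinary ester-enolate silylation (LiN(SiMe3)2, t-BuMe2SiCl, THF/DMPU, −78 °C) to 15.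

### Step 7 (dehydration)

**What may go wrong:**
- DBU may remove a C5 proton of the product and expel the silyloxy group (vinylogous E1cB).
- The aldol adduct may revert under base.

**Fallback:** it sets out from 10 and comes back at 14, and it replaces the aldol and elimination pair (steps 6 and 7) by a Horner–Wadsworth–Emmons olefination.

LiN(i-Pr)2 and ClP(O)(OEt)2 at −78 °C give the ketene acetal phosphate diethyl (4S,5R)-4-{[(TBS)oxy]methyl}-5-(3,4,5-trimethoxyphenyl)-4,5-dihydrofuran-2-yl phosphate F9. A second charge of LiN(i-Pr)2 induces the O-to-C 1,3-phosphoryl shift to diethyl [(4S,5R)-4-{[(TBS)oxy]methyl}-2-oxo-5-(3,4,5-trimethoxyphenyl)oxolan-3-yl]phosphonate F10. NaH (one equivalent, THF, 0 °C) and then 11 deliver 14 with no amidine base present. Either alkene geometry is acceptable.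

## Further compounds

F1 | step 9 | methoxymethyl 2-[5-bromo-2-(methoxymethoxy)phenyl]acetate | COCOC(=O)Cc1cc(Br)ccc1OCOC
F2 | step 9 | 2-[5-bromo-2-(methoxymethoxy)phenyl]acetic acid | COCOc1ccc(Br)cc1CC(=O)O
F3 | step 9 | 2-[5-bromo-2-(methoxymethoxy)phenyl]acetic 2,2-dimethylpropanoic anhydride | COCOc1ccc(Br)cc1CC(=O)OC(=O)C(C)(C)C
F4 | step 9 | (4R)-4-benzyl-3-{[5-bromo-2-(methoxymethoxy)phenyl]acetyl}-1,3-oxazolidin-2-one | COCOc1ccc(Br)cc1CC(=O)N1[C@H](Cc2ccccc2)COC1=O
F5 | step 9 | (4R)-4-benzyl-3-{(2R,3R)-2-[5-bromo-2-(methoxymethoxy)phenyl]-3-hydroxy-3-(3,4,5-trimethoxyphenyl)propanoyl}-1,3-oxazolidin-2-one | COCOc1ccc(Br)cc1[C@H]([C@@H](O)c1cc(OC)c(OC)c(OC)c1)C(=O)N1[C@H](Cc2ccccc2)COC1=O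
F6 | step 9 | (1R,2S)-2-[5-bromo-2-(methoxymethoxy)phenyl]-1-(3,4,5-trimethoxyphenyl)propane-1,3-diol | COCOc1ccc(Br)cc1[C@H]([C@@H](O)c1cc(OC)c(OC)c(OC)c1)CO
F7 | step 9 | [(2R,3S)-5-bromo-2-(3,4,5-trimethoxyphenyl)-2,3-dihydro-1-benzofuran-3-yl]methanol | COc1cc([C@@H]2Oc3ccc(Br)cc3[C@H]2CO)cc(OC)c1OC
F8 | step 8 | (4S,5R)-3-{(E)-3-[(TBS)oxy]prop-1-enyl}-4-{[(TBS)oxy]methyl}-5-(3,4,5-trimethoxyphenyl)oxolan-2-one (epimers at C3) | COc1cc([C@@H]2OC(=O)C(/C=C/CO[Si](C)(C)C(C)(C)C)[C@H]2CO[Si](C)(C)C(C)(C)C)cc(OC)c1OC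
F9 | step 7 | diethyl (4S,5R)-4-{[(TBS)oxy]methyl}-5-(3,4,5-trimethoxyphenyl)-4,5-dihydrofuran-2-yl phosphate | COc1cc([C@@H]2OC(OP(=O)(OCC)OCC)=C[C@H]2CO[Si](C)(C)C(C)(C)C)cc(OC)c1OC
F10 | step 7 | diethyl [(4S,5R)-4-{[(TBS)oxy]methyl}-2-oxo-5-(3,4,5-trimethoxyphenyl)oxolan-3-yl]phosphonate (epimers at C3) | COc1cc([C@@H]2OC(=O)C(P(=O)(OCC)OCC)[C@H]2CO[Si](C)(C)C(C)(C)C)cc(OC)c1OC
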